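Everything rests on cutting the bond between the anisyl carbinol carbon C1 and the branch carbon C2. C2 also bears the CH2O carbon and an allylic CH2 running into the E CH=CH of the 3,4-dimethoxyphenyl ring, so the run CH2O–C2–CH2–CH=CH–aryl is a 5-aryl-penta-2,4-dienoate that has accepted one hydride at its β-carbon. A rhodium-catalysed asymmetric reductive aldol of this planar, achiral dienoate with 4-methoxybenzaldehyde should generate the C2 enolate, forge C1–C2 and set both stereocentres anti in one operation. Ester reduction and a geometry-retaining carbonylative esterification of a Z vinyl iodide at the primary oxygen then complete the (Z)-2-(hydroxymethyl)but-2-enoate.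

Key step: step 2

Remark on the chemistry: the isopropyl Phebox rhodium acetate complex (from valinol) is used as the enantiomer that delivers the (2R,3S) anti aldol from the dienoate. The sense is checked in a test run. The complex is a known catalyst made from the bis(oxazolinyl)benzene, RhCl3·3H2O and AgOAc, and is treated as a reagent.

Step 1
Reactants: 1 (E)-3-(3,4-dimethoxyphenyl)prop-2-enal; 2 tert-butyl 2-(diethoxyphosphoryl)acetate
Product: 3 tert-butyl (2E,4E)-5-(3,4-dimethoxyphenyl)penta-2,4-dienoate
Conditions: NaH (1.1 equiv), THF, 0 °C to rt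
Reagents that add atoms: none
Why: Horner–Wadsworth–Emmons olefination of a non-enolisable enal with a stabilised phosphonate anion should give the new C2=C3 alkene E under thermodynamic control, while the existing E styrene is carried through unchanged.

Step 2
Reactants: 3 tert-butyl (2E,4E)-5-(3,4-dimethoxyphenyl)penta-2,4-dienoate; 4 4-methoxybenzaldehyde
Product: 6 tert-butyl (2R,3S)-2-[(E)-3-(3,4-dimethoxyphenyl)prop-2-en-1-yl]-3-hydroxy-3-(4-methoxyphenyl)propanoate, via diethoxymethylsilyl ether 5 (not isolated)
Conditions: Rh(Phebox-iPr)(OAc)2(H2O) (2 mol%; ligand enantiomer chosen for the drawn configuration; Phebox-iPr = 2,6-bis(4-isopropyl-4,5-dihydrooxazol-2-yl)phenyl), (EtO)2MeSiH (1.6 equiv), 4 (1.5 equiv), toluene, 50 °C; then TBAF/AcOH (1:1), THF, 0 °C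
Reagents that add atoms: none
Why: Proposed new method: the acetate complex and the silane should form a rhodium hydride that adds across the C2=C3–C1=O unit of 3, placing hydride on C3 (the future allylic CH2) and leaving an E rhodium enolate at C2 with the C4=C5 styrene untouched; this enolate binds 4, forms the bond from C2 to the carbinol carbon through a closed chair transition state inside the ligand pocket, and the silane then releases silyl ether 5 and regenerates the hydride. Its nearest precedent in type is the Rh(Phebox)/alkoxyhydrosilane reductive coupling of tert-butyl acrylate with aryl aldehydes, which is anti- and enantioselective, and the same complexes are known to reduce β-substituted enoates and dienoates in the 1,4 sense; what is new is a δ-aryl 2,4-dienoate in the donor role. The step is acyclic, so no ring is formed and no closure mode has to be considered. Both new stereocentres, C2 (R) and the carbinol carbon (S), are set together: the anti relation by the E enolate in the chair, and the absolute sense by the C2-symmetric bis(oxazoline) pincer, which exposes one face of the bound aldehyde. Three selectivities are required, namely hydride to C3 and not C5, anti and not syn, and one aldehyde face; hydride at C3 keeps C4=C5 conjugated to the electron-rich dimethoxyphenyl ring, whose donation also makes C5 a poor hydride acceptor, and the bulky tert-butyl ester favours the E enolate. The neutral coupling and the acetic-acid-buffered fluoride cleavage of 5 keep the anisaldehyde-derived anti aldol away from base (retro-aldol, epimerisation) and from acid (benzylic ionisation).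

Step 3
Reactants: 6 tert-butyl (2R,3S)-2-[(E)-3-(3,4-dimethoxyphenyl)prop-2-en-1-yl]-3-hydroxy-3-(4-methoxyphenyl)propanoate
Product: 7 (1S,2S)-2-[(E)-3-(3,4-dimethoxyphenyl)prop-2-en-1-yl]-1-(4-methoxyphenyl)propane-1,3-diol
Conditions: LiAlH4 (2.5 equiv), THF, −20 to 0 °C; Rochelle salt work-up
Reagents that add atoms: none
Why: LiAlH4 reduction of the ester to the primary alcohol should leave the isolated styrene alone and, run cold, should not trigger retro-aldol of the aluminium aldolate, so both stereocentres are carried over (the C2 descriptor changes from R to S only through the CIP ranking).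

Step 4
Reactants: 8 (E)-but-2-enal
Product: 9 (Z)-2-iodobut-2-enal
Conditions: I2 (1.5 equiv), K2CO3 (1.2 equiv), DMAP (0.2 equiv), THF/H2O (1:1), rt
Reagents that add atoms: iodine, II
Why: α-iodination of an enal by a Baylis–Hillman-type sequence (DMAP adds to C3, the enolate is iodinated at C2, DMAP is expelled) should give the more stable Z iodoenal, with iodine cis to methyl and the formyl group still trans to it.

Step 5
Reactants: 9 (Z)-2-iodobut-2-enal
Product: 10 (Z)-2-iodobut-2-en-1-ol
Conditions: NaBH4, CeCl3·7H2O, MeOH, 0 °C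
Reagents that add atoms: none
Why: Luche reduction delivers hydride 1,2 to the carbonyl of the enal and should leave the C–I bond and the alkene geometry intact.

Step 6
Reactants: 10 (Z)-2-iodobut-2-en-1-ol
Product: 11 (Z)-tert-butyl[(2-iodobut-2-en-1-yl)oxy]dimethylsilane
Conditions: TBSCl, imidazole, CH2Cl2, 0 °C to rt
Reagents that add atoms: tert-butyldimethylsilyl chloride, CC(C)(C)[Si](C)(C)Cl
Why: imidazole-promoted silylation of the primary allylic alcohol masks the hydroxyl that would otherwise capture the acylpalladium of the next step intramolecularly.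

Step 7
Reactants: 7 (1S,2S)-2-[(E)-3-(3,4-dimethoxyphenyl)prop-2-en-1-yl]-1-(4-methoxyphenyl)propane-1,3-diol; 11 (Z)-tert-butyl[(2-iodobut-2-en-1-yl)oxy]dimethylsilane; 12 carbon monoxide
Product: 13 (2S,3S)-2-[(E)-3-(3,4-dimethoxyphenyl)prop-2-en-1-yl]-3-hydroxy-3-(4-methoxyphenyl)propyl (Z)-2-{[(tert-butyldimethylsilyl)oxy]methyl}but-2-enoate
Conditions: PdCl2(PPh3)2 (5 mol%), 11 (1.5 equiv), Et3N (3 equiv), CO (1 atm), DMF, 50 °C
Reagents that add atoms: none
Why: palladium-catalysed alkoxycarbonylation of a vinyl iodide (Heck-type carbonylation), in which zerovalent palladium inserts into the C–I bond with retention, CO inserts, and the unhindered primary hydroxyl of 7 rather than the benzylic one cleaves the acylpalladium, should give the Z ester without a free activated acid that could isomerise to the E ester.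

Step 8
Reactants: 13 (2S,3S)-2-[(E)-3-(3,4-dimethoxyphenyl)prop-2-en-1-yl]-3-hydroxy-3-(4-methoxyphenyl)propyl (Z)-2-{[(tert-butyldimethylsilyl)oxy]methyl}but-2-enoate
Product: 14 (2S,3S)-2-[(E)-3-(3,4-dimethoxyphenyl)prop-2-en-1-yl]-3-hydroxy-3-(4-methoxyphenyl)propyl (Z)-2-(hydroxymethyl)but-2-enoate
Conditions: TBAF/AcOH (1:1, 2 equiv), THF, 0 °C to rt
Reagents that add atoms: none
Why: fluoride cleavage of the primary silyl ether, buffered with acetic acid so that no free alkoxide can start a 1,3-acyl shift or a conjugate addition and the medium never becomes acidic enough to ionise the anisyl carbinol, should release the target.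

Compound list
1 | (E)-3-(3,4-dimethoxyphenyl)prop-2-enal | COc1ccc(/C=C/C=O)cc1OC | starting material
2 | tert-butyl 2-(diethoxyphosphoryl)acetate | CCOP(=O)(OCC)CC(=O)OC(C)(C)C | starting material
3 | tert-butyl (2E,4E)-5-(3,4-dimethoxyphenyl)penta-2,4-dienoate | COc1ccc(/C=C/C=C/C(=O)OC(C)(C)C)cc1OC | intermediate
4 | 4-methoxybenzaldehyde | COc1ccc(C=O)cc1 | starting material
5 | tert-butyl (2R,3S)-3-{[diethoxy(methyl)silyl]oxy}-2-[(E)-3-(3,4-dimethoxyphenyl)prop-2-en-1-yl]-3-(4-methoxyphenyl)propanoate | CC(C)(C)OC(=O)[C@H](C/C=C/c1ccc(OC)c(OC)c1)[C@H](O[Si](C)(OCC)OCC)c1ccc(OC)cc1 | intermediate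
6 | tert-butyl (2R,3S)-2-[(E)-3-(3,4-dimethoxyphenyl)prop-2-en-1-yl]-3-hydroxy-3-(4-methoxyphenyl)propanoate | CC(C)(C)OC(=O)[C@H](C/C=C/c1ccc(OC)c(OC)c1)[C@H](O)c1ccc(OC)cc1 | intermediate
7 | (1S,2S)-2-[(E)-3-(3,4-dimethoxyphenyl)prop-2-en-1-yl]-1-(4-methoxyphenyl)propane-1,3-diol | OC[C@H](C/C=C/c1ccc(OC)c(OC)c1)[C@H](O)c1ccc(OC)cc1 | intermediate
8 | (E)-but-2-enal | C/C=C/C=O | starting material
9 | (Z)-2-iodobut-2-enal | C/C=C(\I)C=O | intermediate
10 | (Z)-2-iodobut-2-en-1-ol | C/C=C(\I)CO | intermediate
11 | (Z)-tert-butyl[(2-iodobut-2-en-1-yl)oxy]dimethylsilane | C/C=C(\I)CO[Si](C)(C)C(C)(C)C | intermediate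
12 | carbon monoxide | [C-]#[O+] | starting material
13 | (2S,3S)-2-[(E)-3-(3,4-dimethoxyphenyl)prop-2-en-1-yl]-3-hydroxy-3-(4-methoxyphenyl)propyl (Z)-2-{[(tert-butyldimethylsilyl)oxy]methyl}but-2-enoate | C/C=C(/CO[Si](C)(C)C(C)(C)C)C(=O)OC[C@H](C/C=C/c1ccc(OC)c(OC)c1)[C@H](O)c1ccc(OC)cc1 | intermediate
14 | (2S,3S)-2-[(E)-3-(3,4-dimethoxyphenyl)prop-2-en-1-yl]-3-hydroxy-3-(4-methoxyphenyl)propyl (Z)-2-(hydroxymethyl)but-2-enoate | C/C=C(/CO)C(=O)OC[C@H](C/C=C/c1ccc(OC)c(OC)c1)[C@H](O)c1ccc(OC)cc1 | target

Total step count: 8
Longest linear sequence: 5 steps (steps 1, 2, 3, 7, 8 from 1; equally steps 4 to 8 from 8)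

Steps most likely to fail

1. Step 2 (labelled). Hydride may go to C5, the enolate may be silylated or protonated before it meets the aldehyde, the aldehyde may be hydrosilylated instead, or the β-substituted enolate may give poor anti or facial selectivity. The fallback uses known chemistry, sets out from 1 and returns at 7. Compound 1 is reduced (NaBH4, CeCl3·7H2O, MeOH, 0 °C) to (E)-3-(3,4-dimethoxyphenyl)prop-2-en-1-ol F1 and brominated (PBr3, Et2O, 0 °C) to 4-[(E)-3-bromoprop-1-en-1-yl]-1,2-dimethoxybenzene F2, which is used at once. Commercial ethyl 3-(4-methoxyphenyl)-3-oxopropanoate (CCOC(=O)CC(=O)c1ccc(OC)cc1) is reduced by Noyori–Ikariya transfer hydrogenation (RuCl(p-cymene)[(S,S)-TsDPEN], HCO2H/Et3N), which should give ethyl (S)-3-hydroxy-3-(4-methoxyphenyl)propanoate F3. Fráter–Seebach alkylation of the dianion of F3 (LDA, 2.2 equiv, THF, −50 °C, then F2 and DMPU) should give ethyl (2R,3S)-2-[(E)-3-(3,4-dimethoxyphenyl)prop-2-en-1-yl]-3-hydroxy-3-(4-methoxyphenyl)propanoate F4. This is the anti isomer, because the electrophile approaches the chelated alkoxide–enolate on the side away from the aryl group. LiAlH4 reduction of F4 under the conditions of step 3 rejoins the route at diol 7.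

2. Step 7. Capture of the acylpalladium by a stoichiometric alcohol may be slow, which would lead to catalyst decay, acylation at the benzylic oxygen or Z-to-E isomerisation. The fallback sets out from 11 and returns at 13, and separates the C–C bond formation from the esterification. Hydroxycarbonylation of 11 (PdCl2(PPh3)2, CO 1 atm, Et3N, DMF/H2O, 50 °C; citric acid work-up) should give (Z)-2-{[(tert-butyldimethylsilyl)oxy]methyl}but-2-enoic acid F5 with the geometry retained. Mitsunobu esterification of F5 with diol 7 (PPh3, DIAD, THF, 0 °C) then activates the primary hydroxyl and lets the carboxylate displace it. The acid therefore never becomes an isomerisation-prone activated acyl species, and 13 is reached.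

3. Step 8. The acyl group may migrate from the primary to the benzylic oxygen, or the allylic alkoxide released by fluoride may cause conjugate addition or alkene isomerisation. The fallback sets out from 10 and returns at 14, and replaces the silyl group by one that comes off without basic fluoride. Compound 10 is silylated (TESCl, imidazole, CH2Cl2, 0 °C) to (Z)-triethyl[(2-iodobut-2-en-1-yl)oxy]silane F6. F6 is carbonylated with 7 under the conditions of step 7 to (2S,3S)-2-[(E)-3-(3,4-dimethoxyphenyl)prop-2-en-1-yl]-3-hydroxy-3-(4-methoxyphenyl)propyl (Z)-2-{[(triethylsilyl)oxy]methyl}but-2-enoate F7. The triethylsilyl ether is then cleaved with HF·pyridine buffered by excess pyridine in THF at 0 °C, a non-basic and only weakly acidic unmasking that should give target 14 directly.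

Further compounds
F1 | step 2 | (E)-3-(3,4-dimethoxyphenyl)prop-2-en-1-ol | COc1ccc(/C=C/CO)cc1OC
F2 | step 2 | 4-[(E)-3-bromoprop-1-en-1-yl]-1,2-dimethoxybenzene | COc1ccc(/C=C/CBr)cc1OC
F3 | step 2 | ethyl (S)-3-hydroxy-3-(4-methoxyphenyl)propanoate | CCOC(=O)C[C@H](O)c1ccc(OC)cc1
F4 | step 2 | ethyl (2R,3S)-2-[(E)-3-(3,4-dimethoxyphenyl)prop-2-en-1-yl]-3-hydroxy-3-(4-methoxyphenyl)propanoate | CCOC(=O)[C@H](C/C=C/c1ccc(OC)c(OC)c1)[C@H](O)c1ccc(OC)cc1
F5 | step 7 | (Z)-2-{[(tert-butyldimethylsilyl)oxy]methyl}but-2-enoic acid | C/C=C(/CO[Si](C)(C)C(C)(C)C)C(=O)O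
F6 | step 8 | (Z)-triethyl[(2-iodobut-2-en-1-yl)oxy]silane | C/C=C(\I)CO[Si](CC)(CC)CC
F7 | step 8 | (2S,3S)-2-[(E)-3-(3,4-dimethoxyphenyl)prop-2-en-1-yl]-3-hydroxy-3-(4-methoxyphenyl)propyl (Z)-2-{[(triethylsilyl)oxy]methyl}but-2-enoate | C/C=C(/CO[Si](CC)(CC)CC)C(=O)OC[C@H](C/C=C/c1ccc(OC)c(OC)c1)[C@H](O)c1ccc(OC)cc1
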